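**Retrosynthetic overview**

1. The decalin is numbered as in the name 2,5,5,8a-tetramethyl-3,4,4a,5,6,7,8,8a-octahydronaphthalen-1-yl: ring A is C4a–C5–C6–C7–C8–C8a (gem-dimethyl at C5), ring B is the cyclohexene C1–C2–C3–C4–C4a–C8a. The target is the (4aS,8aS) trans-decalin carrying a (2R,3E,5E)-2,6-dimethylocta-3,5-dienoic acid chain on C1.
2. Side chain: the diene is cut between chain C4 and C5 (Zr-catalysed carboalumination of a C1-butynyl group, then Pd coupling with (R)-alkenyl iodide 19 made from methyl (S)-3-hydroxy-2-methylpropanoate). The acid comes from a late alcohol oxidation, and the butynyl group from a Negishi coupling on the C1 enol triflate 11.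
3. Ring B is bought as (R)-carvone: its C5–H becomes C4a–H, its 2-methyl enone becomes the C1=C2 tetrasubstituted alkene (reductive enolate triflation), and two α′-alkylations set the quaternary C8a, the second one anti to the isopropenyl group.
4. Ring A is closed last, through the C5–C6 bond, by an iron-hydride hydrogen-atom-transfer 6-endo radical cyclisation of the isopropenyl group onto a 2-sulfonylallyl arm; the sulfone is a traceless activator that is removed in the next step.
5. Enabling feature: in ring A the gem-dimethyl carbon C5 is bonded directly to the ring-fusion CH (C4a), which is a hydrogenated isopropenyl group on a cyclohexane. C5 can therefore be made as a tertiary radical from carvone's isopropenyl carbon, with the alkene CH2 becoming its second methyl. Ring order: B (chiral pool), then A.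

Key step: step 5

Remark: compounds 1, 4, 12 and 16 are taken as commercial; monocyclic intermediates carry cyclohexenone locants (carvone C5 = decalin C4a, carvone C6 = decalin C8a, isopropenyl carbon = decalin C5).

**Route**

Step 1
Reactants: 1 phenyl vinyl sulfone
Product: 2 2-(phenylsulfonyl)prop-2-en-1-ol
Conditions: aq. HCHO (37 %), DABCO (0.5 equiv), THF, rt
Reagents that add atoms: formaldehyde C=O
Why: Morita–Baylis–Hillman α-hydroxymethylation of the vinyl sulfone through the amine-derived α-sulfonyl carbanion should give the allylic alcohol; no stereocenter is formed.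

Step 2
Reactants: 2 2-(phenylsulfonyl)prop-2-en-1-ol
Product: 3 3-bromo-2-(phenylsulfonyl)prop-1-ene
Conditions: PBr3 (0.4 equiv), Et2O, 0 °C
Reagents that add atoms: phosphorus tribromide BrP(Br)Br
Why: Bromination of the primary allylic alcohol (SN2 and SN2′ give the same constitution) should deliver the doubly activated allylic bromide.

Step 3
Reactants: 4 (R)-carvone
Product: 6 (5R)-2,6-dimethyl-5-(prop-1-en-2-yl)cyclohex-2-en-1-one (C6 epimer mixture), via lithium dienolate 5 (not isolated)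
Conditions: LiN(i-Pr)2 (1.1 equiv), THF, −78 °C; MeI, −78 to 0 °C
Reagents that add atoms: iodomethane CI
Why: Kinetic α′-deprotonation gives the cross-conjugated dienolate, whose C-methylation (enolate alkylation) should be clean; the new C6 center forms as an epimer mixture, which does not matter because C6 is made planar again in step 4, and C5 is untouched.

Step 4
Reactants: 6 (5R)-2,6-dimethyl-5-(prop-1-en-2-yl)cyclohex-2-en-1-one and 3 3-bromo-2-(phenylsulfonyl)prop-1-ene
Product: 8 (5S,6S)-2,6-dimethyl-6-[2-(phenylsulfonyl)prop-2-en-1-yl]-5-(prop-1-en-2-yl)cyclohex-2-en-1-one, via lithium enolate 7 (not isolated)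
Conditions: LiN(i-Pr)2 (1.1 equiv), THF, −78 to −20 °C; cannulation into 3 (1.3 equiv), THF, −78 °C
Reagents that add atoms: none
Why: Enolate alkylation by SN2′ addition–elimination on the activated allylic bromide: both C6 epimers of 6 converge on the same tetrasubstituted enolate 7, and the electrophile should enter anti to the pseudoaxial C5 isopropenyl group (1,2-induction), placing the new arm trans and the methyl cis to it, which is the relative configuration of the trans ring fusion (future C4a/C8a); the minor epimer would be removed by chromatography.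

Step 5
Reactants: 8 (5S,6S)-2,6-dimethyl-6-[2-(phenylsulfonyl)prop-2-en-1-yl]-5-(prop-1-en-2-yl)cyclohex-2-en-1-one
Product: 9 (4aS,8aS)-2,5,5,8a-tetramethyl-7-(phenylsulfonyl)-4a,5,6,7,8,8a-hexahydronaphthalen-1(4H)-one (C7 epimer mixture)
Conditions: Fe(acac)3 (0.3 equiv), PhSiH3 (2.5 equiv), EtOH/HOCH2CH2OH 5:1, 0.02 M, degassed, 60 °C
Reagents that add atoms: none
Why: Hydrogen-atom transfer from the iron hydride (generated from Fe(acac)3 and PhSiH3) to the CH2 terminus of the isopropenyl group creates the tertiary radical at decalin C5, which adds to the unsubstituted alkene terminus (decalin C6) of the vinyl sulfone; the α-sulfonyl radical is then reduced by divalent iron and protonated by ethanol. The closest known reaction type is the iron-hydride reductive olefin coupling (hydrogen-atom-transfer Giese reaction) of 1,1-disubstituted alkenes with vinyl sulfones, including intramolecular versions that build quaternary carbons. Ring A (C4a–C5–C6–C7–C8–C8a) is closed in the 6-endo-trig mode through the C5–C6 bond, because 5-exo attack would have to occur at the sulfonyl-bearing carbon and would give an unstabilised primary radical. C5 becomes the gem-dimethyl quaternary carbon (its second methyl is the former alkene CH2) and is not stereogenic; the only new stereocenter, the sulfonyl-bearing C7, is uncontrolled and is erased in step 6, while C4a (from carvone) and C8a (step 4) are untouched, their trans-disposed arms leading only to the trans-fused decalin. The step needs hydrogen-atom transfer to the electron-rich isopropenyl group in preference to the enone and the vinyl sulfone, which the polarity of the iron hydride and high dilution should secure. Because C5 is a radical and not a cation, no 1,2-hydride shift from C4a can scramble the ring-fusion stereocenter.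

Step 6
Reactants: 9 (4aS,8aS)-2,5,5,8a-tetramethyl-7-(phenylsulfonyl)-4a,5,6,7,8,8a-hexahydronaphthalen-1(4H)-one
Product: 11 (4aS,8aS)-2,5,5,8a-tetramethyl-3,4,4a,5,6,7,8,8a-octahydronaphthalen-1-yl trifluoromethanesulfonate, via lithium enolate 10 (not isolated)
Conditions: Li (6 equiv), NH3(l)/THF, t-BuOH (2 equiv), −78 °C; isoprene; evaporation of NH3; PhNTf2 (3 equiv), THF, 0 °C to rt
Reagents that add atoms: N-phenylbis(trifluoromethanesulfonimide) O=S(=O)(N(c1ccccc1)S(=O)(=O)C(F)(F)F)C(F)(F)F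
Why: Dissolving-metal (Birch-type) reduction cleaves the C7–S bond and converts the enone into its lithium enolate, which can only be the C1=C2 enolate because C8a is quaternary, and O-triflation of this enolate (reductive enolate trapping) fixes the tetrasubstituted alkene; the C7 epimers converge and C4a/C8a are not touched.

Step 7
Reactants: 11 (4aS,8aS)-2,5,5,8a-tetramethyl-3,4,4a,5,6,7,8,8a-octahydronaphthalen-1-yl trifluoromethanesulfonate and 12 (4-iodobut-1-yn-1-yl)trimethylsilane
Product: 14 trimethyl{4-[(4aS,8aS)-2,5,5,8a-tetramethyl-3,4,4a,5,6,7,8,8a-octahydronaphthalen-1-yl]but-1-yn-1-yl}silane, via organozinc iodide 13 (not isolated)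
Conditions: 12, Zn dust, LiCl, THF, 40 °C; then 11, PdCl2(dppf) (5 mol %), THF/NMP, 60 °C
Reagents that add atoms: none
Why: Negishi sp2–sp3 coupling of the alkenyl triflate with the primary alkylzinc iodide (from LiCl-assisted zinc insertion into 12) should form the C1–CH2 bond without moving the double bond, the bidentate dppf ligand disfavouring β-hydride elimination.

Step 8
Reactants: 14 trimethyl{4-[(4aS,8aS)-2,5,5,8a-tetramethyl-3,4,4a,5,6,7,8,8a-octahydronaphthalen-1-yl]but-1-yn-1-yl}silane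
Product: 15 (4aS,8aS)-1-(but-3-yn-1-yl)-2,5,5,8a-tetramethyl-3,4,4a,5,6,7,8,8a-octahydronaphthalene
Conditions: K2CO3 (0.2 equiv), MeOH, rt
Reagents that add atoms: none
Why: Base-catalysed methanolysis of the alkynyl C–Si bond (protiodesilylation) frees the terminal alkyne and touches nothing else.

Step 9
Reactants: 16 methyl (S)-3-hydroxy-2-methylpropanoate
Product: 17 methyl (S)-3-[(tert-butyldimethylsilyl)oxy]-2-methylpropanoate
Conditions: TBSCl, imidazole, CH2Cl2, rt
Reagents that add atoms: tert-butyldimethylsilyl chloride CC(C)(C)[Si](C)(C)Cl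
Why: Silyl ether formation at the primary alcohol leaves the α-stereocenter untouched.

Step 10
Reactants: 17 methyl (S)-3-[(tert-butyldimethylsilyl)oxy]-2-methylpropanoate
Product: 18 (S)-3-[(tert-butyldimethylsilyl)oxy]-2-methylpropanal
Conditions: i-Bu2AlH (1.05 equiv), CH2Cl2, −78 °C; cold aqueous tartrate work-up
Reagents that add atoms: none
Why: Partial ester reduction stops at the aldehyde because the tetrahedral aluminium hemiacetal is stable at −78 °C, and the non-basic conditions should keep the α-stereocenter intact.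

Step 11
Reactants: 18 (S)-3-[(tert-butyldimethylsilyl)oxy]-2-methylpropanal
Product: 19 tert-butyl{[(2R,3E)-4-iodo-2-methylbut-3-en-1-yl]oxy}dimethylsilane
Conditions: CrCl2 (6 equiv), CHI3 (2 equiv), THF/dioxane, 0 °C to rt
Reagents that add atoms: iodoform IC(I)I
Why: Takai olefination with the geminal dichromium species from CHI3 and CrCl2 should give the (E)-alkenyl iodide under non-basic conditions that do not epimerise the α-stereocenter (the descriptor changes to R only through the priority rules).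

Step 12
Reactants: 15 (4aS,8aS)-1-(but-3-yn-1-yl)-2,5,5,8a-tetramethyl-3,4,4a,5,6,7,8,8a-octahydronaphthalene and 19 tert-butyl{[(2R,3E)-4-iodo-2-methylbut-3-en-1-yl]oxy}dimethylsilane
Product: 21 tert-butyldimethyl{[(2R,3E,5E)-2,6-dimethyl-8-[(4aS,8aS)-2,5,5,8a-tetramethyl-3,4,4a,5,6,7,8,8a-octahydronaphthalen-1-yl]octa-3,5-dien-1-yl]oxy}silane, via alkenylalane 20 (not isolated)
Conditions: AlMe3 (2.5 equiv), Cp2ZrCl2 (0.3 equiv), CH2Cl2, 0 °C to rt; then 19, Pd(PPh3)4 (5 mol %), ZnCl2 (1 equiv), THF, rt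
Reagents that add atoms: trimethylaluminium C[Al](C)C
Why: Zirconium-catalysed syn-carboalumination (Negishi carboalumination) puts methyl on the internal and aluminium on the terminal alkyne carbon, fixing the (5E) trisubstituted alkene, and the palladium-catalysed cross-coupling of the alkenylalane with 19 (zinc-assisted transmetalation) proceeds with retention at both alkenes to give the (3E,5E)-diene.

Step 13
Reactants: 21 tert-butyldimethyl{[(2R,3E,5E)-2,6-dimethyl-8-[(4aS,8aS)-2,5,5,8a-tetramethyl-3,4,4a,5,6,7,8,8a-octahydronaphthalen-1-yl]octa-3,5-dien-1-yl]oxy}silane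
Product: 22 (2R,3E,5E)-2,6-dimethyl-8-[(4aS,8aS)-2,5,5,8a-tetramethyl-3,4,4a,5,6,7,8,8a-octahydronaphthalen-1-yl]octa-3,5-dien-1-ol
Conditions: Bu4NF, THF, 0 °C to rt
Reagents that add atoms: none
Why: Fluoride-mediated cleavage of the silyl ether frees the primary alcohol without touching the diene or the stereocenters.

Step 14
Reactants: 22 (2R,3E,5E)-2,6-dimethyl-8-[(4aS,8aS)-2,5,5,8a-tetramethyl-3,4,4a,5,6,7,8,8a-octahydronaphthalen-1-yl]octa-3,5-dien-1-ol
Product: 24 (2R,3E,5E)-2,6-dimethyl-8-[(4aS,8aS)-2,5,5,8a-tetramethyl-3,4,4a,5,6,7,8,8a-octahydronaphthalen-1-yl]octa-3,5-dienoic acid (target), via aldehyde 23 (not isolated)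
Conditions: TEMPO (0.2 equiv), PhI(OAc)2 (1.2 equiv), CH2Cl2, 0 °C; then NaClO2, NaH2PO4, 2-methyl-2-butene (30 equiv), t-BuOH/H2O, 0 °C
Reagents that add atoms: sodium chlorite [Na+].[O-]Cl=O
Why: Nitroxyl-catalysed oxidation to the aldehyde under non-basic conditions, followed at once by a cold, buffered Pinnick oxidation with an olefinic hypochlorite scavenger, should give the acid without epimerisation at C2 or migration of the C3=C4 double bond.

**Compound list**

1 | phenyl vinyl sulfone | C=CS(=O)(=O)c1ccccc1 | starting material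
2 | 2-(phenylsulfonyl)prop-2-en-1-ol | C=C(CO)S(=O)(=O)c1ccccc1 | intermediate
3 | 3-bromo-2-(phenylsulfonyl)prop-1-ene | C=C(CBr)S(=O)(=O)c1ccccc1 | intermediate
4 | (R)-carvone, (5R)-2-methyl-5-(prop-1-en-2-yl)cyclohex-2-en-1-one | CC1=CC[C@@H](C(C)=C)CC1=O | starting material
5 | lithium (3R)-6-methyl-3-(prop-1-en-2-yl)cyclohexa-1,5-dien-1-olate (formed in the flask) | CC1=CC[C@@H](C(C)=C)C=C1O[Li] | intermediate
6 | (5R)-2,6-dimethyl-5-(prop-1-en-2-yl)cyclohex-2-en-1-one, mixture of C6 epimers | CC1=CC[C@@H](C(C)=C)C(C)C1=O | intermediate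
7 | lithium (3S)-2,6-dimethyl-3-(prop-1-en-2-yl)cyclohexa-1,5-dien-1-olate (formed in the flask) | CC1=CC[C@@H](C(C)=C)C(C)=C1O[Li] | intermediate
8 | (5S,6S)-2,6-dimethyl-6-[2-(phenylsulfonyl)prop-2-en-1-yl]-5-(prop-1-en-2-yl)cyclohex-2-en-1-one | CC1=CC[C@@H](C(C)=C)[C@](C)(CC(=C)S(=O)(=O)c2ccccc2)C1=O | intermediate
9 | (4aS,8aS)-2,5,5,8a-tetramethyl-7-(phenylsulfonyl)-4a,5,6,7,8,8a-hexahydronaphthalen-1(4H)-one, mixture of C7 epimers | CC1=CC[C@H]2C(C)(C)CC(S(=O)(=O)c3ccccc3)C[C@]2(C)C1=O | intermediate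
10 | lithium (4aS,8aS)-2,5,5,8a-tetramethyl-3,4,4a,5,6,7,8,8a-octahydronaphthalen-1-olate (formed in the flask) | CC1=C(O[Li])[C@@]2(C)CCCC(C)(C)[C@@H]2CC1 | intermediate
11 | (4aS,8aS)-2,5,5,8a-tetramethyl-3,4,4a,5,6,7,8,8a-octahydronaphthalen-1-yl trifluoromethanesulfonate | CC1=C(OS(=O)(=O)C(F)(F)F)[C@@]2(C)CCCC(C)(C)[C@@H]2CC1 | intermediate
12 | (4-iodobut-1-yn-1-yl)trimethylsilane | C[Si](C)(C)C#CCCI | starting material
13 | [4-(trimethylsilyl)but-3-yn-1-yl]zinc iodide (formed in the flask) | C[Si](C)(C)C#CCC[Zn]I | intermediate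
14 | trimethyl{4-[(4aS,8aS)-2,5,5,8a-tetramethyl-3,4,4a,5,6,7,8,8a-octahydronaphthalen-1-yl]but-1-yn-1-yl}silane | CC1=C(CCC#C[Si](C)(C)C)[C@@]2(C)CCCC(C)(C)[C@@H]2CC1 | intermediate
15 | (4aS,8aS)-1-(but-3-yn-1-yl)-2,5,5,8a-tetramethyl-3,4,4a,5,6,7,8,8a-octahydronaphthalene | CC1=C(CCC#C)[C@@]2(C)CCCC(C)(C)[C@@H]2CC1 | intermediate
16 | methyl (S)-3-hydroxy-2-methylpropanoate | COC(=O)[C@@H](C)CO | starting material
17 | methyl (S)-3-[(tert-butyldimethylsilyl)oxy]-2-methylpropanoate | COC(=O)[C@@H](C)CO[Si](C)(C)C(C)(C)C | intermediate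
18 | (S)-3-[(tert-butyldimethylsilyl)oxy]-2-methylpropanal | O=C[C@@H](C)CO[Si](C)(C)C(C)(C)C | intermediate
19 | tert-butyl{[(2R,3E)-4-iodo-2-methylbut-3-en-1-yl]oxy}dimethylsilane | I/C=C/[C@@H](C)CO[Si](C)(C)C(C)(C)C | intermediate
20 | dimethyl{(1E)-2-methyl-4-[(4aS,8aS)-2,5,5,8a-tetramethyl-3,4,4a,5,6,7,8,8a-octahydronaphthalen-1-yl]but-1-en-1-yl}alane (formed in the flask) | CC1=C(CC/C(C)=C/[Al](C)C)[C@@]2(C)CCCC(C)(C)[C@@H]2CC1 | intermediate
21 | tert-butyldimethyl{[(2R,3E,5E)-2,6-dimethyl-8-[(4aS,8aS)-2,5,5,8a-tetramethyl-3,4,4a,5,6,7,8,8a-octahydronaphthalen-1-yl]octa-3,5-dien-1-yl]oxy}silane | CC1=C(CC/C(C)=C/C=C/[C@@H](C)CO[Si](C)(C)C(C)(C)C)[C@@]2(C)CCCC(C)(C)[C@@H]2CC1 | intermediate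
22 | (2R,3E,5E)-2,6-dimethyl-8-[(4aS,8aS)-2,5,5,8a-tetramethyl-3,4,4a,5,6,7,8,8a-octahydronaphthalen-1-yl]octa-3,5-dien-1-ol | CC1=C(CC/C(C)=C/C=C/[C@@H](C)CO)[C@@]2(C)CCCC(C)(C)[C@@H]2CC1 | intermediate
23 | (2R,3E,5E)-2,6-dimethyl-8-[(4aS,8aS)-2,5,5,8a-tetramethyl-3,4,4a,5,6,7,8,8a-octahydronaphthalen-1-yl]octa-3,5-dienal (formed in the flask) | CC1=C(CC/C(C)=C/C=C/[C@@H](C)C=O)[C@@]2(C)CCCC(C)(C)[C@@H]2CC1 | intermediate
24 | (2R,3E,5E)-2,6-dimethyl-8-[(4aS,8aS)-2,5,5,8a-tetramethyl-3,4,4a,5,6,7,8,8a-octahydronaphthalen-1-yl]octa-3,5-dienoic acid | CC1=C(CC/C(C)=C/C=C/[C@@H](C)C(=O)O)[C@@]2(C)CCCC(C)(C)[C@@H]2CC1 | target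

**Step count and risks**

Total step count: 14. Longest linear sequence: 10 steps (steps 1, 2, 4, 5, 6, 7, 8, 12, 13, 14).

Step 5 (key step). What may go wrong: the tertiary radical is reduced by a second hydrogen-atom transfer before it cyclises, or hydrogen-atom transfer goes to the vinyl sulfone first so that the cyclisation runs in the wrong sense. The fallback uses carbenoid chemistry with a cyclopropane as a temporary ring; it sets out from 6 and comes back at 10 (and from there to 11 as in step 6). Enolate 7, made as in step 4, is alkylated with ethyl bromoacetate to ethyl 2-[(1S,6S)-1,3-dimethyl-2-oxo-6-(prop-1-en-2-yl)cyclohex-3-en-1-yl]acetate F1. LiOH in THF/H2O gives 2-[(1S,6S)-1,3-dimethyl-2-oxo-6-(prop-1-en-2-yl)cyclohex-3-en-1-yl]acetic acid F2. (COCl)2 gives 2-[(1S,6S)-1,3-dimethyl-2-oxo-6-(prop-1-en-2-yl)cyclohex-3-en-1-yl]acetyl chloride F3, and CH2N2 converts it into (5S,6S)-6-(3-diazo-2-oxopropyl)-2,6-dimethyl-5-(prop-1-en-2-yl)cyclohex-2-en-1-one F4. Rh2(OAc)4 in CH2Cl2 adds the carbenoid carbon across the isopropenyl double bond (intramolecular cyclopropanation), which forms the C5–C6 bond of ring A as part of a cyclopropane and gives (4aS,8aS)-2,5,8a-trimethyl-5,6-methano-4a,5,6,8a-tetrahydronaphthalene-1,7(4H,8H)-dione F5. Li in NH3 then opens the cyclopropane bond that overlaps with the C7 carbonyl (C6–CH2), so that the cyclopropane CH2 becomes the second methyl on C5, and also reduces the enone; after NH4Cl this gives (4aS,8aS)-2,5,5,8a-tetramethyl-3,4,4a,5,6,8a-hexahydronaphthalene-1,7(2H,8H)-dione F6. TsNHNH2 should condense only with the less hindered C7 ketone to give the 7-(4-methylbenzenesulfonyl)hydrazone of that dione F7, and catecholborane/NaOAc reduces it to (4aS,8aS)-2,5,5,8a-tetramethyloctahydronaphthalen-1(2H)-one F8. LiN(i-Pr)2 converts F8 into lithium enolate 10.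

Step 7. What may go wrong: slow oxidative addition and transmetalation at the tetrasubstituted triflate next to the quaternary C8a, so that β-hydride elimination or protonolysis of the alkylmetal takes over. The fallback builds the chain one carbon at a time; it sets out from 11 and comes back at 14. Pd(OAc)2/PPh3, CO (1 atm), MeOH and Et3N in DMF (alkoxycarbonylation) give methyl (4aS,8aS)-2,5,5,8a-tetramethyl-3,4,4a,5,6,7,8,8a-octahydronaphthalene-1-carboxylate F9. i-Bu2AlH gives [(4aS,8aS)-2,5,5,8a-tetramethyl-3,4,4a,5,6,7,8,8a-octahydronaphthalen-1-yl]methanol F10, and PBr3 gives (4aS,8aS)-1-(bromomethyl)-2,5,5,8a-tetramethyl-3,4,4a,5,6,7,8,8a-octahydronaphthalene F11. Alkylation with [3-(trimethylsilyl)prop-2-yn-1-yl]lithium F12 (from 1-(trimethylsilyl)propyne and n-BuLi, THF, −78 °C) forms the CH2–CH2 bond by SN2 at the primary allylic carbon and gives 14.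

Step 14. What may go wrong: epimerisation at C2 or migration of the C3=C4 double bond into conjugation while the β,γ-unsaturated aldehyde exists, and attack of hypochlorite on the electron-rich alkenes. The fallback makes the carboxylic acid on the small fragment and joins the fragments by Suzuki–Miyaura coupling, so that no oxidation is run on the polyene; it sets out from 19 and 15 and comes back at 24. Bu4NF converts 19 into (2R,3E)-4-iodo-2-methylbut-3-en-1-ol F13, and CrO3/H2SO4 in acetone at 0 °C (Jones oxidation, acidic medium) gives (2R,3E)-4-iodo-2-methylbut-3-enoic acid F14, whose enantiomeric purity can be checked at this stage. Alkyne 15 is carboaluminated as in step 12 to 20 and iodinated (I2, THF, −30 °C) to (4aS,8aS)-1-[(3E)-4-iodo-3-methylbut-3-en-1-yl]-2,5,5,8a-tetramethyl-3,4,4a,5,6,7,8,8a-octahydronaphthalene F15. Miyaura borylation (B2pin2, PdCl2(dppf), KOPh, toluene, 50 °C) gives 2-{(1E)-2-methyl-4-[(4aS,8aS)-2,5,5,8a-tetramethyl-3,4,4a,5,6,7,8,8a-octahydronaphthalen-1-yl]but-1-en-1-yl}-4,4,5,5-tetramethyl-1,3,2-dioxaborolane F16. Coupling of F16 with F14 (Pd(PPh3)4, aq. K3PO4, THF, 50 °C), in which the carboxylate should be configurationally stable, gives 24.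

**Further compounds**

F1 | step 5 | ethyl 2-[(1S,6S)-1,3-dimethyl-2-oxo-6-(prop-1-en-2-yl)cyclohex-3-en-1-yl]acetate | CC1=CC[C@@H](C(C)=C)[C@](C)(CC(=O)OCC)C1=O
F2 | step 5 | 2-[(1S,6S)-1,3-dimethyl-2-oxo-6-(prop-1-en-2-yl)cyclohex-3-en-1-yl]acetic acid | CC1=CC[C@@H](C(C)=C)[C@](C)(CC(=O)O)C1=O
F3 | step 5 | 2-[(1S,6S)-1,3-dimethyl-2-oxo-6-(prop-1-en-2-yl)cyclohex-3-en-1-yl]acetyl chloride | CC1=CC[C@@H](C(C)=C)[C@](C)(CC(=O)Cl)C1=O
F4 | step 5 | (5S,6S)-6-(3-diazo-2-oxopropyl)-2,6-dimethyl-5-(prop-1-en-2-yl)cyclohex-2-en-1-one | CC1=CC[C@@H](C(C)=C)[C@](C)(CC(=O)C=[N+]=[N-])C1=O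
F5 | step 5 | (4aS,8aS)-2,5,8a-trimethyl-5,6-methano-4a,5,6,8a-tetrahydronaphthalene-1,7(4H,8H)-dione (cyclopropane across C5–C6, configuration there not defined) | CC1=CC[C@H]2C3(C)CC3C(=O)C[C@]2(C)C1=O
F6 | step 5 | (4aS,8aS)-2,5,5,8a-tetramethyl-3,4,4a,5,6,8a-hexahydronaphthalene-1,7(2H,8H)-dione (C2 epimers) | CC1CC[C@H]2C(C)(C)CC(=O)C[C@]2(C)C1=O
F7 | step 5 | 7-(4-methylbenzenesulfonyl)hydrazone of (4aS,8aS)-2,5,5,8a-tetramethyl-3,4,4a,5,6,8a-hexahydronaphthalene-1,7(2H,8H)-dione | CC1CC[C@H]2C(C)(C)CC(=NNS(=O)(=O)c3ccc(C)cc3)C[C@]2(C)C1=O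
F8 | step 5 | (4aS,8aS)-2,5,5,8a-tetramethyloctahydronaphthalen-1(2H)-one (C2 epimers) | CC1CC[C@H]2C(C)(C)CCC[C@]2(C)C1=O
F9 | step 7 | methyl (4aS,8aS)-2,5,5,8a-tetramethyl-3,4,4a,5,6,7,8,8a-octahydronaphthalene-1-carboxylate | CC1=C(C(=O)OC)[C@@]2(C)CCCC(C)(C)[C@@H]2CC1
F10 | step 7 | [(4aS,8aS)-2,5,5,8a-tetramethyl-3,4,4a,5,6,7,8,8a-octahydronaphthalen-1-yl]methanol | CC1=C(CO)[C@@]2(C)CCCC(C)(C)[C@@H]2CC1
F11 | step 7 | (4aS,8aS)-1-(bromomethyl)-2,5,5,8a-tetramethyl-3,4,4a,5,6,7,8,8a-octahydronaphthalene | CC1=C(CBr)[C@@]2(C)CCCC(C)(C)[C@@H]2CC1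
F12 | step 7 | [3-(trimethylsilyl)prop-2-yn-1-yl]lithium | [Li]CC#C[Si](C)(C)C
F13 | step 14 | (2R,3E)-4-iodo-2-methylbut-3-en-1-ol | I/C=C/[C@@H](C)CO
F14 | step 14 | (2R,3E)-4-iodo-2-methylbut-3-enoic acid | I/C=C/[C@@H](C)C(=O)O
F15 | step 14 | (4aS,8aS)-1-[(3E)-4-iodo-3-methylbut-3-en-1-yl]-2,5,5,8a-tetramethyl-3,4,4a,5,6,7,8,8a-octahydronaphthalene | CC1=C(CC/C(C)=C/I)[C@@]2(C)CCCC(C)(C)[C@@H]2CC1
F16 | step 14 | 2-{(1E)-2-methyl-4-[(4aS,8aS)-2,5,5,8a-tetramethyl-3,4,4a,5,6,7,8,8a-octahydronaphthalen-1-yl]but-1-en-1-yl}-4,4,5,5-tetramethyl-1,3,2-dioxaborolane | CC1=C(CC/C(C)=C/B3OC(C)(C)C(C)(C)O3)[C@@]2(C)CCCC(C)(C)[C@@H]2CC1
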